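**Strategy.** Ring B of the chromanone is cut at O1–C8a and C4a–C4. The key step exploits that O1 (on C8a) and the acyl carbon C4 (on C4a) are ortho neighbours on ring A, with C4a next to the C5 oxygen, while O1–C2–C3–C4 is an anti 3-oxy-2-methylbutanoyl unit from the chiral pool. In one fluoride-triggered operation a 3,5-bis(MOM)-4-prenylbenzyne takes up the alkoxide oxygen at C8a and the acyl carbon at C4a, closing ring B with both stereocentres already in place. Precursors: an ortho-silylaryl triflate from phloroglucinol and the O-silylated Weinreb amide of Fráter–Seebach ester 14. C8 is alkylated afterwards by iminium catalysis.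

Key step: step 10

Remark on the chemistry: ester 14 is advanced to the trimethylsilyl ether of its N-methoxy-N-methylamide before the annulation, so that fluoride frees the alkoxide without any O–H proton and no alkoxide leaving group meets the enolisable chromanone. The bonds formed and the ring closed are unchanged. Adduct 19 and lactol 24 are carried as epimer mixtures at centres that later vanish.

Step 1
Reactants: 1 phloroglucinol
Product: 2 3,5-bis(methoxymethoxy)phenol
Conditions: MOMCl (2.1 equiv), iPr2NEt, CH2Cl2–DMF, 0 °C to rt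
Reagents that add atoms: chloromethyl methyl ether, COCCl
Why: Williamson-type O-alkylation with the chloromethyl ether is statistical, so the bis-ether 2 should be separable from the mono- and tris-ethers, the former of which can be resubmitted.

Step 2
Reactants: 2 3,5-bis(methoxymethoxy)phenol
Product: 3 [3,5-bis(methoxymethoxy)phenoxy]tri(propan-2-yl)silane
Conditions: iPr3SiCl, imidazole, DMF, rt
Reagents that add atoms: chlorotri(propan-2-yl)silane, CC(C)[Si](Cl)(C(C)C)C(C)C
Why: Imidazole-promoted O-silylation of the remaining phenol should install a bulky silyl ether that withstands alkyllithiums and does not direct metalation to its own ortho carbons.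

Step 3
Reactants: 3 [3,5-bis(methoxymethoxy)phenoxy]tri(propan-2-yl)silane; 4 prenyl bromide (1-bromo-3-methylbut-2-ene)
Product: 6 [3,5-bis(methoxymethoxy)-4-(3-methylbut-2-en-1-yl)phenoxy]tri(propan-2-yl)silane, via aryllithium 5 (not isolated)
Conditions: n-BuLi, THF, 0 °C; then 4, −78 °C to rt
Reagents that add atoms: none
Why: Directed ortho-metalation should take place at the one carbon flanked by both MOM ethers (cooperative chelation, the silyl ether shielding the other two), and aryllithium 5 should be alkylated by SN2 displacement at the primary carbon of 4.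

Step 4
Reactants: 6 [3,5-bis(methoxymethoxy)-4-(3-methylbut-2-en-1-yl)phenoxy]tri(propan-2-yl)silane
Product: 7 3,5-bis(methoxymethoxy)-4-(3-methylbut-2-en-1-yl)phenol
Conditions: Bu4NF, AcOH, THF, 0 °C
Reagents that add atoms: none
Why: Fluoride-induced cleavage of the aryl silyl ether, driven by the Si–F bond and buffered by AcOH, should free the phenol without touching the MOM ethers or the alkene.

Step 5
Reactants: 7 3,5-bis(methoxymethoxy)-4-(3-methylbut-2-en-1-yl)phenol
Product: 8 2-bromo-3,5-bis(methoxymethoxy)-4-(3-methylbut-2-en-1-yl)phenol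
Conditions: NBS (1.0 equiv), CH2Cl2, −78 °C
Reagents that add atoms: N-bromosuccinimide, O=C1CCC(=O)N1Br
Why: Electrophilic aromatic bromination should occur ortho to the free hydroxyl (both ortho carbons are equivalent, the para carbon is blocked) far faster than attack on the trisubstituted alkene at −78 °C, and one equivalent should hold it at monobromination.

Step 6
Reactants: 8 2-bromo-3,5-bis(methoxymethoxy)-4-(3-methylbut-2-en-1-yl)phenol
Product: 11 3,5-bis(methoxymethoxy)-4-(3-methylbut-2-en-1-yl)-2-(trimethylsilyl)phenyl trifluoromethanesulfonate, via silyl ether 9 (not isolated), via lithium phenoxide 10 (not isolated)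
Conditions: (Me3Si)2NH, THF, 65 °C, then evaporation; n-BuLi, THF, −100 to −78 °C; Tf2O, −78 °C to rt
Reagents that add atoms: hexamethyldisilazane, C[Si](C)(C)N[Si](C)(C)C; trifluoromethanesulfonic anhydride, O=S(=O)(OS(=O)(=O)C(F)(F)F)C(F)(F)F
Why: O-silylation, bromine–lithium exchange and retro-Brook rearrangement (1,3-shift of silicon from O to C) should give lithium phenoxide 10, which Tf2O traps, the standard access to ortho-silylaryl triflates.

Step 7
Reactants: 12 methyl (3S)-3-hydroxybutanoate
Product: 14 methyl (2S,3S)-3-hydroxy-2-methylbutanoate, via dilithium alkoxide enolate 13 (not isolated)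
Conditions: LDA (2.2 equiv), THF, −50 to −20 °C; MeI, DMPU, −78 to 0 °C; then AcOH
Reagents that add atoms: iodomethane, CI
Why: Fráter–Seebach alkylation, in which the chelated dianion 13 should be methylated on the face opposite to the C3 methyl group, setting C2 as S, anti to the (3S) carbinol.

Step 8
Reactants: 14 methyl (2S,3S)-3-hydroxy-2-methylbutanoate
Product: 15 (2S,3S)-3-hydroxy-N-methoxy-N,2-dimethylbutanamide
Conditions: MeNH(OMe)·HCl, iPrMgCl, THF, −20 to 0 °C
Reagents that add atoms: N,O-dimethylhydroxylamine hydrochloride, CNOC.Cl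
Why: Aminolysis of the ester by the chloromagnesium amide made in the flask (Weinreb amide formation) should be faster at −20 °C than enolisation, the hydroxyl being carried as its magnesium alkoxide, so both stereocentres should be kept.

Step 9
Reactants: 15 (2S,3S)-3-hydroxy-N-methoxy-N,2-dimethylbutanamide
Product: 16 (2S,3S)-N-methoxy-N,2-dimethyl-3-[(trimethylsilyl)oxy]butanamide
Conditions: Me3SiCl, imidazole, CH2Cl2, 0 °C
Reagents that add atoms: chlorotrimethylsilane, C[Si](C)(C)Cl
Why: Standard silylation of a secondary alcohol should mask the only O–H proton as a fluoride-labile trimethylsilyl ether.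

Step 10
Reactants: 11 3,5-bis(methoxymethoxy)-4-(3-methylbut-2-en-1-yl)-2-(trimethylsilyl)phenyl trifluoromethanesulfonate; 16 (2S,3S)-N-methoxy-N,2-dimethyl-3-[(trimethylsilyl)oxy]butanamide
Product: 20 (2S,3S)-5,7-bis(methoxymethoxy)-2,3-dimethyl-6-(3-methylbut-2-en-1-yl)-2,3-dihydro-4H-chromen-4-one, via cesium alkoxide 17 (not isolated), via aryne 18 (not isolated), via tetrahedral adduct 19 (not isolated)
Conditions: 16 (1.5 equiv), CsF (3 equiv), 18-crown-6, THF, 0 °C to rt; then AcOH, H2O, 0 °C
Reagents that add atoms: none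
Why: Proposed new method: fluoride cleaves the O–Si bond of 16 to give the proton-free alkoxide 17 and, by 1,2-elimination of Me3SiF and triflate from 11, the aryne 18; 17 adds to the aryne carbon remote from the C5 MOM ether (future C8a, bond O1–C8a), and the aryl anion left at C4a attacks the amide carbonyl in a 6-exo-trig acyl substitution (bond C4a–C4) that closes ring B as the tetrahedral adduct 19, which becomes the ketone only on the acidic quench. The closest known reactions are the tandem addition–acylation of arynes with salicylate esters that gives xanthones, the insertion of arynes into unsaturated carboxylic acids that ends in chroman-4-ones, and Parham-type cyclisation of aryllithiums onto N-methoxy-N-methylamides; an aliphatic alkoxide carrying a β-acyl acceptor has not been used in this way. No stereocentre is made: the C2–O bond is never broken and C3 cannot be enolised while the carbonyl stays masked as 19, so the anti (2S,3S) amide should map onto the trans chromanone. The regioselectivity needed (oxygen at C8a, acyl at C4a) is secured by the C5 alkoxy group, which distorts and polarises the aryne so that the nucleophile attacks the carbon flanked only by C8–H and the charge develops beside the inductively withdrawing oxygen. Acylation should win over protonation of the aryl anion because the flask holds no O–H group (silyl ether, amide acceptor, THF), and the amide resists the retro-aldol and elimination paths open to an ester.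

Step 11
Reactants: 20 (2S,3S)-5,7-bis(methoxymethoxy)-2,3-dimethyl-6-(3-methylbut-2-en-1-yl)-2,3-dihydro-4H-chromen-4-one
Product: 21 (2S,3S)-5,7-dihydroxy-2,3-dimethyl-6-(3-methylbut-2-en-1-yl)-2,3-dihydro-4H-chromen-4-one
Conditions: HCl (1.25 M in MeOH), rt
Reagents that add atoms: none
Why: Acid-catalysed acetal exchange with methanol should remove both MOM ethers (the chelated C5 one first) under conditions too mild to cyclise the prenyl group onto a phenol or to enolise C3.

Step 12
Reactants: 21 (2S,3S)-5,7-dihydroxy-2,3-dimethyl-6-(3-methylbut-2-en-1-yl)-2,3-dihydro-4H-chromen-4-one; 22 (2E)-hex-2-enal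
Product: 24 (2S,3S,10R)-5,8-dihydroxy-2,3-dimethyl-6-(3-methylbut-2-en-1-yl)-10-propyl-2,3,9,10-tetrahydro-4H,8H-pyrano[2,3-f]chromen-4-one (lactol between the C7 oxygen and the aldehyde carbon, C8 epimers), via open-chain aldehyde 23 (not isolated)
Conditions: (S)-2-[diphenyl(trimethylsilyloxy)methyl]pyrrolidine (20 mol %), PhCO2H (20 mol %), CH2Cl2, 0 °C to rt
Reagents that add atoms: none
Why: Iminium-ion catalysis (organocatalytic Friedel–Crafts-type conjugate addition of a phenol to an enal) should join the β-carbon of 22 to C8, the only unsubstituted ring carbon and ortho to the C7 hydroxyl, on the face of the s-trans E-iminium ion not shielded by the diphenyl(silyloxy)methyl group of the S catalyst, which sets the benzylic carbon as R, after which aldehyde 23 should close onto the C7 hydroxyl as the lactol.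

Step 13
Reactants: 24 lactol (2S,3S,10R)-5,8-dihydroxy-2,3-dimethyl-6-(3-methylbut-2-en-1-yl)-10-propyl-2,3,9,10-tetrahydro-4H,8H-pyrano[2,3-f]chromen-4-one
Product: 25 (2S,3S,10R)-5-hydroxy-2,3-dimethyl-6-(3-methylbut-2-en-1-yl)-10-propyl-2,3,9,10-tetrahydro-4H,8H-pyrano[2,3-f]chromene-4,8-dione
Conditions: [C5H5NH][CrO3Cl], NaOAc, 4 Å molecular sieves, CH2Cl2, rt
Reagents that add atoms: none
Why: Oxidation of a lactol to the lactone by buffered hexavalent chromium should leave the chelated C5 phenol, the ketone and the trisubstituted alkene untouched.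

Step 14
Reactants: 25 (2S,3S,10R)-5-hydroxy-2,3-dimethyl-6-(3-methylbut-2-en-1-yl)-10-propyl-2,3,9,10-tetrahydro-4H,8H-pyrano[2,3-f]chromene-4,8-dione
Product: 26 methyl (3R)-3-[(2S,3S)-5,7-dihydroxy-2,3-dimethyl-6-(3-methylbut-2-en-1-yl)-4-oxo-3,4-dihydro-2H-chromen-8-yl]hexanoate (CNP0068017.2)
Conditions: MeOH, Et3N (0.2 equiv), 0 °C to rt
Reagents that add atoms: methanol, CO
Why: Amine-catalysed methanolysis (transesterification) of the aryl ester in neat methanol should open the lactone because the departing C7 phenol is a vinylogous acid para to the ketone, and so weak a base should neither epimerise C3 nor open ring B.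

**Compound list**

1 | phloroglucinol (benzene-1,3,5-triol) | Oc1cc(O)cc(O)c1 | starting material
2 | 3,5-bis(methoxymethoxy)phenol | COCOc1cc(O)cc(OCOC)c1 | intermediate
3 | [3,5-bis(methoxymethoxy)phenoxy]tri(propan-2-yl)silane | COCOc1cc(O[Si](C(C)C)(C(C)C)C(C)C)cc(OCOC)c1 | intermediate
4 | prenyl bromide (1-bromo-3-methylbut-2-ene) | CC(C)=CCBr | starting material
5 | {2,6-bis(methoxymethoxy)-4-[tri(propan-2-yl)silyloxy]phenyl}lithium | [Li]c1c(OCOC)cc(O[Si](C(C)C)(C(C)C)C(C)C)cc1OCOC | intermediate
6 | [3,5-bis(methoxymethoxy)-4-(3-methylbut-2-en-1-yl)phenoxy]tri(propan-2-yl)silane | COCOc1cc(O[Si](C(C)C)(C(C)C)C(C)C)cc(OCOC)c1CC=C(C)C | intermediate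
7 | 3,5-bis(methoxymethoxy)-4-(3-methylbut-2-en-1-yl)phenol | COCOc1cc(O)cc(OCOC)c1CC=C(C)C | intermediate
8 | 2-bromo-3,5-bis(methoxymethoxy)-4-(3-methylbut-2-en-1-yl)phenol | COCOc1cc(O)c(Br)c(OCOC)c1CC=C(C)C | intermediate
9 | [2-bromo-3,5-bis(methoxymethoxy)-4-(3-methylbut-2-en-1-yl)phenoxy]trimethylsilane | COCOc1cc(O[Si](C)(C)C)c(Br)c(OCOC)c1CC=C(C)C | intermediate
10 | lithium 3,5-bis(methoxymethoxy)-4-(3-methylbut-2-en-1-yl)-2-(trimethylsilyl)phenoxide | [Li+].[O-]c1cc(OCOC)c(CC=C(C)C)c(OCOC)c1[Si](C)(C)C | intermediate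
11 | 3,5-bis(methoxymethoxy)-4-(3-methylbut-2-en-1-yl)-2-(trimethylsilyl)phenyl trifluoromethanesulfonate | C[Si](C)(C)c1c(OS(=O)(=O)C(F)(F)F)cc(OCOC)c(CC=C(C)C)c1OCOC | intermediate
12 | methyl (3S)-3-hydroxybutanoate | O[C@@H](C)CC(=O)OC | starting material
13 | dilithium (3S)-1-methoxybut-1-ene-1,3-diolate (alkoxide enolate of 12) | [Li+].[Li+].[O-][C@@H](C)C=C([O-])OC | intermediate
14 | methyl (2S,3S)-3-hydroxy-2-methylbutanoate | O[C@@H](C)[C@H](C)C(=O)OC | intermediate
15 | (2S,3S)-3-hydroxy-N-methoxy-N,2-dimethylbutanamide | O[C@@H](C)[C@H](C)C(=O)N(C)OC | intermediate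
16 | (2S,3S)-N-methoxy-N,2-dimethyl-3-[(trimethylsilyl)oxy]butanamide | C[Si](C)(C)O[C@@H](C)[C@H](C)C(=O)N(C)OC | intermediate
17 | cesium (2S,3S)-4-[methoxy(methyl)amino]-3-methyl-4-oxobutan-2-olate | [Cs+].[O-][C@@H](C)[C@H](C)C(=O)N(C)OC | intermediate
18 | 3,5-bis(methoxymethoxy)-4-(3-methylbut-2-en-1-yl)benzyne | C1#CC(OCOC)=C(CC=C(C)C)C(OCOC)=C1 | intermediate
19 | cesium (2S,3S)-4-[methoxy(methyl)amino]-5,7-bis(methoxymethoxy)-2,3-dimethyl-6-(3-methylbut-2-en-1-yl)-3,4-dihydro-2H-chromen-4-olate (C4 epimers) | COCOc1cc2O[C@@H](C)[C@H](C)C([O-])(N(C)OC)c2c(OCOC)c1CC=C(C)C.[Cs+] | intermediate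
20 | (2S,3S)-5,7-bis(methoxymethoxy)-2,3-dimethyl-6-(3-methylbut-2-en-1-yl)-2,3-dihydro-4H-chromen-4-one | c1c(OCOC)c(CC=C(C)C)c(OCOC)c2c1O[C@@H](C)[C@H](C)C2=O | intermediate
21 | (2S,3S)-5,7-dihydroxy-2,3-dimethyl-6-(3-methylbut-2-en-1-yl)-2,3-dihydro-4H-chromen-4-one | c1c(O)c(CC=C(C)C)c(O)c2c1O[C@@H](C)[C@H](C)C2=O | intermediate
22 | (2E)-hex-2-enal | CCC/C=C/C=O | starting material
23 | (3R)-3-[(2S,3S)-5,7-dihydroxy-2,3-dimethyl-6-(3-methylbut-2-en-1-yl)-4-oxo-3,4-dihydro-2H-chromen-8-yl]hexanal | CCC[C@H](CC=O)c1c(O)c(CC=C(C)C)c(O)c2c1O[C@@H](C)[C@H](C)C2=O | intermediate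
24 | (2S,3S,10R)-5,8-dihydroxy-2,3-dimethyl-6-(3-methylbut-2-en-1-yl)-10-propyl-2,3,9,10-tetrahydro-4H,8H-pyrano[2,3-f]chromen-4-one (C8 epimers) | CCC[C@@H]1CC(O)Oc2c1c3O[C@@H](C)[C@H](C)C(=O)c3c(O)c2CC=C(C)C | intermediate
25 | (2S,3S,10R)-5-hydroxy-2,3-dimethyl-6-(3-methylbut-2-en-1-yl)-10-propyl-2,3,9,10-tetrahydro-4H,8H-pyrano[2,3-f]chromene-4,8-dione | CCC[C@@H]1CC(=O)Oc2c1c3O[C@@H](C)[C@H](C)C(=O)c3c(O)c2CC=C(C)C | intermediate
26 | methyl (3R)-3-[(2S,3S)-5,7-dihydroxy-2,3-dimethyl-6-(3-methylbut-2-en-1-yl)-4-oxo-3,4-dihydro-2H-chromen-8-yl]hexanoate | CCC[C@H](CC(=O)OC)c1c(O)c(CC=C(C)C)c(O)c2c1O[C@@H](C)[C@H](C)C2=O | target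

**Step count.** Total: 14 steps. Longest linear sequence: 11 steps (steps 1–6, then 10–14); the chiral partner takes steps 7–9.

**Steps most likely to fail**

1. Step 10 (Proposed new method). The aryl anion may be protonated or may pick up silicon before it reaches the amide carbonyl, or the alkoxide may be used up in side-paths, so that ring B does not close. The fallback uses known chemistry only; it sets out from bromophenol 8 and comes back at 20. An Evans syn aldol reaction of (4S)-4-benzyl-3-propanoyl-1,3-oxazolidin-2-one with acetaldehyde (Bu2BOTf, iPr2NEt) would give (4S)-4-benzyl-3-[(2S,3R)-3-hydroxy-2-methylbutanoyl]-1,3-oxazolidin-2-one F1. Transamidation (MeNH(OMe)·HCl, AlMe3) would give the syn amide (2S,3R)-3-hydroxy-N-methoxy-N,2-dimethylbutanamide F2. Mitsunobu etherification of 8 with F2 (PPh3, DIAD), with inversion at the carbinol carbon, would give (2S,3S)-3-[2-bromo-3,5-bis(methoxymethoxy)-4-(3-methylbut-2-en-1-yl)phenoxy]-N-methoxy-N,2-dimethylbutanamide F3. Bromine–lithium exchange (t-BuLi, THF, −100 °C) and Parham cyclisation of the aryllithium onto the amide would then return to 20.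

2. Step 12. The acyl-deactivated ring may add too slowly to the iminium ion, with competing condensation at the aldehyde carbon or poor facial selectivity. The fallback sets out from 21 (with 22) and comes back at 25, bypassing 24. It uses oxidative N-heterocyclic carbene catalysis: a chiral aminoindanol-derived triazolium salt, a weak base and 3,3',5,5'-tetra-tert-butyl-4,4'-diphenoquinone would turn 22 into an α,β-unsaturated acyl azolium. This should acylate the C7 oxygen, deliver the β-carbon to C8 by [3,3] rearrangement and lactonise. The catalyst enantiomer would be chosen for the 10R series. No compound outside the list is made (F0).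

3. Step 5. Electrophilic bromine may attack the prenyl alkene or brominate both ortho carbons. The fallback sets out from 7 and comes back at 11, introducing silicon by directed ortho-metalation instead. Isopropyl isocyanate (cat. Et3N) would give 3,5-bis(methoxymethoxy)-4-(3-methylbut-2-en-1-yl)phenyl N-(propan-2-yl)carbamate F4. N-Silylation (Me3SiOTf, TMEDA), ortho-lithiation between the carbamate and the neighbouring MOM ether (n-BuLi, TMEDA, Et2O, −78 °C) and Me3SiCl would give 3,5-bis(methoxymethoxy)-4-(3-methylbut-2-en-1-yl)-2-(trimethylsilyl)phenyl N-(propan-2-yl)carbamate F5 after acidic work-up. Cleavage with Et2NH and DBU and triflation of the phenoxide in the same flask with PhN(SO2CF3)2 would return to 11.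

**Further compounds**

F1 | step 10 | (4S)-4-benzyl-3-[(2S,3R)-3-hydroxy-2-methylbutanoyl]-1,3-oxazolidin-2-one | O[C@H](C)[C@H](C)C(=O)N1[C@@H](Cc2ccccc2)COC1=O
F2 | step 10 | (2S,3R)-3-hydroxy-N-methoxy-N,2-dimethylbutanamide | O[C@H](C)[C@H](C)C(=O)N(C)OC
F3 | step 10 | (2S,3S)-3-[2-bromo-3,5-bis(methoxymethoxy)-4-(3-methylbut-2-en-1-yl)phenoxy]-N-methoxy-N,2-dimethylbutanamide | Brc1c(OCOC)c(CC=C(C)C)c(OCOC)cc1O[C@@H](C)[C@H](C)C(=O)N(C)OC
F0 | step 12 | none | none
F4 | step 5 | 3,5-bis(methoxymethoxy)-4-(3-methylbut-2-en-1-yl)phenyl N-(propan-2-yl)carbamate | CC(C)NC(=O)Oc1cc(OCOC)c(CC=C(C)C)c(OCOC)c1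
F5 | step 5 | 3,5-bis(methoxymethoxy)-4-(3-methylbut-2-en-1-yl)-2-(trimethylsilyl)phenyl N-(propan-2-yl)carbamate | CC(C)NC(=O)Oc1cc(OCOC)c(CC=C(C)C)c(OCOC)c1[Si](C)(C)C
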